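(The data come from a simulation from invented constants, noise included.)

The north vessel is closed, stirred and isothermal, and its charge stands next to the alder run: partner and free catalyst are the same, and substrate is 20 mM against 22 mM.

| flask | substrate | partner | free catalyst | remark | time |
|---|---|---|---|---|---|
| alder | 22 mM | 22 mM | 0.40 mM | run made earlier |  |
| elm | 190 mM | 22 mM | 0.40 mM | run made earlier |  |
| north | 20 mM | 22.0 mM | 0.40 mM |  | 25 h |
| north-west | 60 mM | 22.0 mM | 0.40 mM |  | 25 h |
| west | 200 mM | 22.0 mM | 0.40 mM |  | 25 h |
| east | 500 mM | 22.0 mM | 0.40 mM |  | 25 h |
| south-east | 1500 mM | 22.0 mM | 0.40 mM |  | 25 h |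

| run | time / h | product / % | substrate / % |
|---|---|---|---|
| alder | 2.00 | 13.0 | 85.8 |
| alder | 6.00 | 14.9 | 84.4 |
| alder | 12.0 | 13.2 | 87.4 |
| alder | 20.0 | 14.6 | 84.8 |
| elm | 2.00 | 1.2 | 99.0 |
| elm | 6.00 | 3.8 | 99.4 |
| elm | 12.0 | 2.2 | 98.1 |
| elm | 20.0 | 0.8 | 97.7 |

(standard deviation of a reading: 1 percentage point)

- the numbers in the tables scatter with a standard deviation of 1 percentage point
- "hardly changes" means that all values lie within two and a half points (for a concentration: within two and a half percent of the largest)
- a step back or a flat step of under half a percent of the largest counts as no turn

* [product] at the end for north, north-west, west, east, south-east, in this order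
* how the row runs (hardly changes / falls all the way / rises, then falls / rises all the way / falls, then rises)

So I ask whether the alder stop belongs to the substrate as a percentage or to something else as an amount. Alder product does not climb from 2.00 h to 20.0 h, so I average the readings of each run and turn them into amounts:

alder: 3.06 mM

elm: 3.80 mM

The alder percentage applied to the elm charge comes to 26.5 mM, and the elm amount lies far below that. The gap between the two amounts is 0.740 mM, which is less than one point of an elm reading, 1.90 mM. One point of an alder reading is worth 0.220 mM, so I take my figure from alder, the finer of the two:

3.06 mM / 0.40 mM = 7.66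

This number, the product made per catalyst charged before the flask stops, is what I call the stopping count. North carries 0.40 mM of catalyst, so my own reckoning is

7.66 × 0.40 mM = 3.06 mM

In north that is 15.3% of the substrate, and I expect the same amount along the row.

The forecast also gives 3.1 mM at each point, so the row hardly changes. One of its grounds reads “Partner and substrate are both left in large excess, so neither is exhausted”.

The flasks give 2.90 mM, 3.02 mM, 3.06 mM, 3.07 mM and 3.07 mM, so the row rises all the way.

    partner + free catalyst → catalyst intermediate A (k = 2300 /M/h)
    substrate + catalyst intermediate A → catalyst intermediate B (k = 3100 /M/h)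
    catalyst intermediate B → released group + catalyst intermediate C (k = 290 /h)
    catalyst intermediate C ⇌ catalyst intermediate D (K = 0.540, k = 22.0 /h)
    catalyst intermediate D ⇌ free catalyst + product (K = 0.00310 M, k = 120 /h)
    crystals ⇌ released group, rate k6*(cs6 - [released group]) while solid is left; crystals form when [released group] > cs6 (solubility = 13.0 mM, k = 7.70 /h)
    partner → decomposed reagent (k = 1.30 /h)

The stopping count comes to 7.25 in north and 7.67 in south-east, beside 7.66 from alder. In north, partner, the limiting reagent, stands at 0% of its charge after 25.0 h, and 18.8 mM of it has become decomposed reagent. That decomposition is one part of the reason for the stop in north: without it, north gives 17.5 mM of product instead of 2.90 mM.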